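**Strategy.** Everything rests on cutting ring C (cyclobutane C5–C6–C6'–C5') at C5–C6 and C5'–C6'. The vicinal spiro carbons C5 and C5' each carry a lactone oxygen (O1, O1') and a carboxyl-level carbon (C4, C4' of butenolide rings A and B). This is the substitution pattern of the alkene carbons of dihydroxyfumaric acid, while C6–C6' is acetylene. A sensitised [2+2] photocycloaddition of acetylene to an acyclic dimethyl fumarate bearing one hexanoyloxy and one (R)-3-silyloxyhexanoyloxy group therefore forms both bonds, ring C and both quaternary centres at once. The cyclobutene is dibrominated immediately, before a double Dieckmann closure and enol-to-bromide exchange raise rings A and B.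

Key step: step 6

Labels: ring A = O1–C2(=O)–C3(butyl)=C4(Br)–C5. Ring B = O1'–C2'(=O)–C3'(side chain)=C4'(Br)–C5'. Ring C = C5–C6–C6'–C5'. C7' = side-chain carbinol carbon. The same labels are used for these atoms in the earlier intermediates.

Remark on the chemistry: the target SMILES decodes as 5S, 5'S (O1 and O1' trans on ring C), 6R, 6'R and 7'R. The two ring-C bromines are trans to each other, and each is trans to the ring oxygen on the neighbouring spiro carbon. The route is planned for exactly this isomer.

**Step 1**
Reactants: 1 methyl 3-oxohexanoate
Product: 2 methyl (3R)-3-hydroxyhexanoate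
Conditions: H2 (50 bar), RuCl2[(R)-BINAP] (0.1 mol%), MeOH, 50 °C
Reagents that add atoms: none
Why: Noyori asymmetric hydrogenation of a β-keto ester, in which chelation of the keto ester to the (R)-BINAP ruthenium hydride exposes one carbonyl face only and so sets the (R)-carbinol centre that becomes C7'.

**Step 2**
Reactants: 2 methyl (3R)-3-hydroxyhexanoate
Product: 3 methyl (3R)-3-(tert-butyldimethylsilyloxy)hexanoate
Conditions: TBSCl, imidazole, DMF, rt
Reagents that add atoms: tert-butyldimethylsilyl chloride CC(C)(C)[Si](C)(C)Cl
Why: Imidazole-promoted O-silylation gives a silyl ether that has no chromophore, is inert to bromine and tolerates cold amide base, and the stereocentre is not touched.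

**Step 3**
Reactants: 3 methyl (3R)-3-(tert-butyldimethylsilyloxy)hexanoate
Product: 4 (3R)-3-(tert-butyldimethylsilyloxy)hexanoic acid
Conditions: LiOH, THF/MeOH/H2O, 0 °C to rt; then 1 M HCl to pH 3
Reagents that add atoms: lithium hydroxide [Li+].[OH-]
Why: Saponification of an unhindered methyl ester is faster at this temperature than β-elimination of the silyloxy group, so the acid should form with C7' intact.

**Step 4**
Reactants: 5 dimethyl dihydroxyfumarate; 6 hexanoyl chloride
Product: 7 dimethyl (E)-2-(hexanoyloxy)-3-hydroxybut-2-enedioate
Conditions: 5 (2.5 equiv), pyridine (1.1 equiv), THF, argon, −20 to 0 °C, slow addition of 6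
Reagents that add atoms: none
Why: Pyridine-mediated O-acylation of an enediol is steered to the mono-ester by an excess of the cheap enediol and by the lower nucleophilicity of the remaining enol once its neighbour is acylated, and the sparingly soluble surplus of 5 is removed by filtration and chromatography.

**Step 5**
Reactants: 4 (3R)-3-(tert-butyldimethylsilyloxy)hexanoic acid; 7 dimethyl (E)-2-(hexanoyloxy)-3-hydroxybut-2-enedioate
Product: 9 dimethyl (E)-2-(hexanoyloxy)-3-{[(3R)-3-(tert-butyldimethylsilyloxy)hexanoyl]oxy}but-2-enedioate, via acid chloride 8 (not isolated)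
Conditions: 4, Me2C=C(Cl)NMe2, CH2Cl2, 0 °C; then 7, pyridine, −20 °C to rt
Reagents that add atoms: none
Why: Acid chloride formation with an α-chloroenamine liberates no acid that could strip the silyl ether, the following enol O-acylation uses a base too weak to cause ketene formation or β-elimination, and any Z isomer is harmless because sensitised irradiation interconverts the two alkene geometries.

**Step 6**
Reactants: 9 dimethyl (E)-2-(hexanoyloxy)-3-{[(3R)-3-(tert-butyldimethylsilyloxy)hexanoyl]oxy}but-2-enedioate; 10 acetylene
Product: 11 dimethyl (1R,2R)-1-(hexanoyloxy)-2-{[(3R)-3-(tert-butyldimethylsilyloxy)hexanoyl]oxy}cyclobut-3-ene-1,2-dicarboxylate (acyloxy groups trans)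
Conditions: acetylene (1 atm, continuous stream, saturated solution), acetophenone (0.3 equiv), acetone, −60 °C, hν (medium-pressure Hg lamp, Pyrex, λ > 300 nm); chromatographic separation of the diastereomers
Reagents that add atoms: none
Why: Acetophenone absorbs the Pyrex-filtered light, which 9 itself does not take up (so singlet acyl shifts of the enol esters are avoided), and passes its triplet energy to the tetrasubstituted alkene, whose twisted triplet bonds through one oxygenated carbon to acetylene to give a 1,4-biradical that is captodatively stabilised at the other oxygenated carbon by its ester and acyloxy groups. The closest known reaction types are the sensitised [2+2] photocycloadditions of acetylene to maleic anhydride derivatives and of alkenes to fumarates. Ring C closes after intersystem crossing by radical recombination of the 1,4-biradical, so the mode is a stepwise [2+2] that ends in a four-membered radical-radical closure and leaves a cyclobutene. The relative configuration at C5 and C5' is controlled by the E geometry of 9 and by bond rotation in the triplet and in the biradical, which let the two acyloxy groups and the two ester groups settle on opposite faces before the second bond forms. The absolute configuration is not induced, so the (1R,2R) and (1S,2S) rings should arise in similar amounts and are distinguished only as diastereomers through the (R)-silyloxy centre, which is why 11 is taken out by chromatography. The step needs capture of a short-lived triplet to compete with decay by twisting, which the very high solubility of acetylene in cold acetone secures, and it needs the product to persist, which is secured because 11 no longer holds the conjugated chromophore and cannot accept energy from the sensitiser.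

**Step 7**
Reactants: 11 dimethyl (1R,2R)-1-(hexanoyloxy)-2-{[(3R)-3-(tert-butyldimethylsilyloxy)hexanoyl]oxy}cyclobut-3-ene-1,2-dicarboxylate
Product: 12 dimethyl (1R,2R,3R,4R)-3,4-dibromo-1-(hexanoyloxy)-2-{[(3R)-3-(tert-butyldimethylsilyloxy)hexanoyl]oxy}cyclobutane-1,2-dicarboxylate (bromines trans to each other, each trans to the vicinal acyloxy oxygen)
Conditions: Br2 (1.2 equiv), Bu4NBr (1 equiv), CH2Cl2, −20 °C to rt, dark
Reagents that add atoms: bromine BrBr
Why: Bromide-assisted ionic anti addition of Br2 through a bromonium ion makes C6 and C6' trans, and since both faces of the pseudo-C2-symmetric cyclobutene lead to the same products the only open choice is which end of the bromonium ion is opened, a choice made here while C4 and C4' are still freely rotating ester groups of no greater reach than the acyloxy groups, so that dipole repulsion should keep the bridging bromine and the incoming bromide away from the neighbouring C–O bonds and place each bromine trans to the vicinal acyloxy oxygen, whereas after lactone closure and C4/C4' bromination the vinylic bromines would cover exactly the two sites that must be filled; the added bromide also suppresses acyloxy participation.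

**Step 8**
Reactants: 12 dimethyl (1R,2R,3R,4R)-3,4-dibromo-1-(hexanoyloxy)-2-{[(3R)-3-(tert-butyldimethylsilyloxy)hexanoyl]oxy}cyclobutane-1,2-dicarboxylate
Product: 13 bis(tetronic acid): (5S,5'S,6R,6'R)-6,6'-dibromo dispiro compound with ring A = 3-butyl-4-hydroxybutenolide and ring B = 4'-hydroxy-3'-[(1R)-1-(tert-butyldimethylsilyloxy)butyl]butenolide
Conditions: LiN(SiMe3)2 (4.5 equiv), THF, −78 to −30 °C; cold 1 M HCl quench; used at once
Reagents that add atoms: none
Why: Twofold Dieckmann condensation of α-acyloxy esters, the standard entry to spiro tetronic acids, in which each ester enolate attacks its geminal methyl ester (five-membered closure is preferred over attack on the vicinal ester, as with O-acyl malates), deprotonation of each tetronic acid makes the closure irreversible, the β-silyloxy enolate is kept cold against β-elimination, and the trans-dibromide offers the hindered amide no antiperiplanar H/Br pair, so all five stereocentres should be retained.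

**Step 9**
Reactants: 13 bis(tetronic acid)
Product: 14 (5S,5'S,6R,6'R)-4,4',6,6'-tetrabromo dispiro bis(butenolide) with 3-butyl on ring A and 3'-[(1R)-1-(tert-butyldimethylsilyloxy)butyl] on ring B
Conditions: (COBr)2 (3 equiv), DMF (3 equiv), 2,6-di-tert-butylpyridine (2.5 equiv), CH2Cl2, 0 °C to rt
Reagents that add atoms: oxalyl bromide O=C(Br)C(=O)Br
Why: Vilsmeier-type deoxybromination of tetronic acids, in which each enol oxygen (C3 and C3' are fully substituted, so only oxygen reacts) attacks the bromoiminium salt and bromide then displaces the resulting leaving group by addition-elimination at C4 and C4', while the hindered pyridine traps HBr so that neither the silyl ether nor the C7'–O bond is ionised and no stereocentre is involved.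

**Step 10**
Reactants: 14 tetrabromo bis(butenolide) silyl ether
Product: 15 (5S,5'S,6R,6'R)-4,4',6,6'-tetrabromo dispiro bis(butenolide) with 3-butyl on ring A and 3'-[(1R)-1-hydroxybutyl] on ring B
Conditions: HF·pyridine, THF, 0 °C to rt (plastic vessel)
Reagents that add atoms: none
Why: Fluoride-mediated desilylation under acidic, weakly nucleophilic conditions cleaves only the Si–O bond, so C7' keeps its configuration and the base-sensitive bromobutenolides and secondary bromides are spared.

**Step 11**
Reactants: 15 tetrabromo bis(butenolide) alcohol
Product: 16 CNP0268004.1, (5S,5'S,6R,6'R)-4,4',6,6'-tetrabromo dispiro bis(butenolide) with 3-butyl on ring A and 3'-[(1R)-1-acetoxybutyl] on ring B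
Conditions: Ac2O (3 equiv), Sc(OTf)3 (2 mol%), MeCN, 0 °C
Reagents that add atoms: acetic anhydride CC(=O)OC(C)=O
Why: Lewis-acid-catalysed acetylation of a secondary alcohol occurs at oxygen with retention at C7' and needs no amine that could add to the β-bromobutenolides or remove HBr.

**Compound list**
1 | methyl 3-oxohexanoate | CCCC(=O)CC(=O)OC | starting material
2 | methyl (3R)-3-hydroxyhexanoate | COC(=O)C[C@@H](CCC)O | intermediate
3 | methyl (3R)-3-(tert-butyldimethylsilyloxy)hexanoate | COC(=O)C[C@@H](CCC)O[Si](C)(C)C(C)(C)C | intermediate
4 | (3R)-3-(tert-butyldimethylsilyloxy)hexanoic acid | OC(=O)C[C@@H](CCC)O[Si](C)(C)C(C)(C)C | intermediate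
5 | dimethyl dihydroxyfumarate | COC(=O)/C(O)=C(\O)C(=O)OC | starting material
6 | hexanoyl chloride | CCCCCC(Cl)=O | starting material
7 | dimethyl (E)-2-(hexanoyloxy)-3-hydroxybut-2-enedioate | CCCCCC(=O)O/C(C(=O)OC)=C(/O)C(=O)OC | intermediate
8 | (3R)-3-(tert-butyldimethylsilyloxy)hexanoyl chloride | ClC(=O)C[C@@H](CCC)O[Si](C)(C)C(C)(C)C | intermediate
9 | dimethyl (E)-2-(hexanoyloxy)-3-{[(3R)-3-(tert-butyldimethylsilyloxy)hexanoyl]oxy}but-2-enedioate | CCCCCC(=O)O/C(C(=O)OC)=C(/OC(=O)C[C@@H](CCC)O[Si](C)(C)C(C)(C)C)C(=O)OC | intermediate
10 | acetylene | C#C | starting material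
11 | dimethyl (1R,2R)-1-(hexanoyloxy)-2-{[(3R)-3-(tert-butyldimethylsilyloxy)hexanoyl]oxy}cyclobut-3-ene-1,2-dicarboxylate | COC(=O)[C@@]1(OC(=O)CCCCC)C=C[C@]1(OC(=O)C[C@@H](CCC)O[Si](C)(C)C(C)(C)C)C(=O)OC | intermediate
12 | dimethyl (1R,2R,3R,4R)-3,4-dibromo-1-(hexanoyloxy)-2-{[(3R)-3-(tert-butyldimethylsilyloxy)hexanoyl]oxy}cyclobutane-1,2-dicarboxylate | COC(=O)[C@@]1(OC(=O)CCCCC)[C@@H](Br)[C@H](Br)[C@]1(OC(=O)C[C@@H](CCC)O[Si](C)(C)C(C)(C)C)C(=O)OC | intermediate
13 | (5S,5'S,6R,6'R,7'R) dibromo bis(tetronic acid) silyl ether | CCCCC1=C(O)[C@@]2(OC1=O)[C@@H](Br)[C@H](Br)[C@@]21OC(=O)C([C@@H](CCC)O[Si](C)(C)C(C)(C)C)=C1O | intermediate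
14 | (5S,5'S,6R,6'R,7'R) tetrabromo bis(butenolide) silyl ether | CCCCC1=C(Br)[C@@]2(OC1=O)[C@@H](Br)[C@H](Br)[C@@]21OC(=O)C([C@@H](CCC)O[Si](C)(C)C(C)(C)C)=C1Br | intermediate
15 | (5S,5'S,6R,6'R,7'R) tetrabromo bis(butenolide) alcohol | CCCCC1=C(Br)[C@@]2(OC1=O)[C@@H](Br)[C@H](Br)[C@@]21OC(=O)C([C@@H](CCC)O)=C1Br | intermediate
16 | CNP0268004.1 | CCCCC1=C(Br)[C@@]2(OC1=O)[C@@H](Br)[C@H](Br)[C@@]21OC(=O)C([C@@H](CCC)OC(C)=O)=C1Br | target

**Step count and risks**

Total step count: 11. Longest linear sequence: 10 (steps 1–3 and 5–11).

Steps most likely to fail:

1. **Step 6.**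
   - What may go wrong: radiationless decay of the twisted triplet and E/Z cycling may outrun capture by the dissolved gas. Alternatively, the vinyl-radical end of the biradical may abstract hydrogen from an acyl chain before ring closure.
   - Fallback (sets out from 9, comes back at 11): the gaseous alkyne is replaced by a liquid acetylene surrogate. Compound 9 is irradiated with the same sensitiser in (E)-1,2-dichloroethene as co-solvent. This is a known enoate–alkene [2+2] photocycloaddition in which the trap is present in multimolar concentration and the biradical end is an alkyl radical rather than a vinyl radical.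
   - This should give the dichlorocyclobutane diester F1 (chlorine-bearing carbons as a mixture), and the trans (1R,2R) core is selected by chromatography. Activated Zn dust in warm ethanol then removes both chlorines by reductive 1,2-elimination and returns cyclobutene 11.

2. **Step 7.**
   - What may go wrong: there may be poor discrimination between the two ends of the bromonium ion, so that bromide also enters next to the acyloxy oxygen. Acyloxy participation may also compete.
   - Fallback (sets out from 11, comes back at 11): kinetic control is given up for a separate-and-recycle loop. The addition is run without regard to selectivity and 12 is drawn off by chromatography.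
   - The unwanted (1R,2R,3S,4S) trans-dibromide F2 is reduced with Zn dust in THF/AcOH at 0 °C (reductive 1,2-debromination). This regenerates 11 for the next pass, so the material converges on 12. The loop is available only at this stage, because later intermediates carry reducible vinylic bromides.

3. **Step 8.**
   - What may go wrong: silyloxide may be lost by β-elimination from the ring-B acyl enolate, HBr or Br2 may be lost to the strong base, or closure may occur onto the vicinal ester.
   - Fallback (sets out from 12, comes back at 13): the hard lithium enolates are replaced by a titanium-mediated Dieckmann condensation (TiCl4, Bu3N, CH2Cl2, −78 to 0 °C).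
   - Here the Lewis acid activates the acceptor ester and a soft titanium enolate forms with a tertiary amine only, a manifold known to tolerate alkyl halides. The detour makes no new compound (F0).

**Further compounds**
F1 | step 6 | dimethyl (1R,2R)-3,4-dichloro-1-(hexanoyloxy)-2-{[(3R)-3-(tert-butyldimethylsilyloxy)hexanoyl]oxy}cyclobutane-1,2-dicarboxylate (CHCl centres as a mixture) | COC(=O)[C@@]1(OC(=O)CCCCC)C(Cl)C(Cl)[C@]1(OC(=O)C[C@@H](CCC)O[Si](C)(C)C(C)(C)C)C(=O)OC
F2 | step 7 | dimethyl (1R,2R,3S,4S)-3,4-dibromo-1-(hexanoyloxy)-2-{[(3R)-3-(tert-butyldimethylsilyloxy)hexanoyl]oxy}cyclobutane-1,2-dicarboxylate | COC(=O)[C@@]1(OC(=O)CCCCC)[C@H](Br)[C@@H](Br)[C@]1(OC(=O)C[C@@H](CCC)O[Si](C)(C)C(C)(C)C)C(=O)OC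
F0 | step 8 | none | none
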